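The protic impurity is what separates blue from grey, which share their free monomer and initiator loading.

the same everywhere: free monomer 0.19 M; initiator 0.2 mol%
- autumn: protic impurity 0.056 M; run made earlier
- midnight: protic impurity 0.20 M; run made earlier
- blue: protic impurity 0.0380 M; time 5.0 min
- grey: protic impurity 0.150 M; time 5.0 min

| run | time / min | monomer in chains / % |
|---|---|---|
| autumn | 0.417 | 19.5 |
| autumn | 0.667 | 24.9 |
| autumn | 1.00 | 35.3 |
| autumn | 2.00 | 51.6 |
| autumn | 3.00 | 60.1 |
| autumn | 5.00 | 65.9 |
| midnight | 0.333 | 9.7 |
| midnight | 1.00 | 11.3 |
| midnight | 2.00 | 11.3 |
| midnight | 2.50 | 10.4 |
| midnight | 4.00 | 10.3 |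
| midnight | 5.00 | 10.5 |

(scatter of a reading: 1 percentage point)

1. which of the two ends with the longer chains by the average number of monomer units in a chain (living and dead chains, two that joined counted as one) ("neither" if they lie within 10%) (blue / grey / neither)
2. average number of monomer units in a chain (living and dead chains, two that joined counted as one) at the end, blue
3. average number of monomer units in a chain (living and dead chains, two that joined counted as one) at the end, grey

- the average divides the monomer in chains by the number of chains, living and dead together; two radicals that join make one chain
- the earlier runs were read with a standard deviation of 1 percentage point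
- the earlier runs do not show the number of chains; that part of a forecast is a guess

Our first estimate lets each impurity take one free monomer and gives chains the remainder. For autumn that ceiling is 70.5%, and the reading at 5.00 min is 65.9%, still climbing. But midnight objects: its impurity exceeds its free monomer, so the subtraction gives −0.0100 M, yet the plateau reads 10.5%. So the two compete.

We freeze what looks nearly constant: chains take free monomer pseudo-first-order at a per minute, impurity at k·c(protic impurity). Free monomer cancels from the ratio, and integrating gives c(monomer in chains) = B·ln(charged impurity/impurity left), with B = a/k. Taking midnight's free monomer to end at nil, its last reading gives 0.0105 M. This is the capture concentration, the impurity level at which chains and impurity take free monomer equally fast.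

For grey, chains receive the excess of free monomer over impurity plus the impurity left, and solving this with B gives 0.0428 M, or 22.5%. Blue raises a doubt: we expect its free monomer to outlast the impurity, and its ceiling of 80.0% to be approached slowly. Autumn's gaps to its ceiling give a reading of 0.470 min⁻¹, which leaves blue 0.137 M. The number of chains remains unseen. With equal loadings we guess equal counts, so blue should be longer, by a factor of 3.20.

The forecast says blue, with 400 (150 to 800) for blue and 88 (35 to 180) for grey, counting “about one chain per initiator”. The flask gives 1180 for blue and 346 for grey.

    initiator → 2 initiating radical (k = 0.00130 s⁻¹)
    free monomer + initiating radical → growing radical + monomer in chains (k = 1.90 × 10⁷ L mol⁻¹ s⁻¹)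
    free monomer + growing radical → monomer in chains + growing radical, rate k3*[growing radical]*[free monomer] (k = 4.80 × 10⁵ L mol⁻¹ s⁻¹)
    2 growing radical → dead chain (k = 9.20 × 10⁸ L mol⁻¹ s⁻¹)
    2 free monomer → homo dimer (k = 1.40 × 10⁻⁴ L mol⁻¹ s⁻¹)
    protic impurity + free monomer → quenched substrate (k = 1.00 L mol⁻¹ s⁻¹)

Blue and grey end with equal dead chain, 1.23 × 10⁻⁴ M and 1.23 × 10⁻⁴ M, but hold 76.1% and 22.3% of monomer in chains. The difference in impurity charge is the main reason for the gap: with that difference taken away, grey gives 1180, not 346. B is the growth constant times growing radical over the quench constant, and while free monomer lasts, growing radical goes with the root of initiator. At 0.8 mol% of initiator, grey's neighbour therefore has B of 0.0210 M, giving 0.0531 M, or 28.0%. That neighbour gives 28.1% of monomer in chains, with an average length of 167.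

(The numbers in the tables come from a simulation for an exercise; the scatter is artificial.)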